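Atom labels follow flavanone numbering (O1, C2, C3, C4, C4a, C5–C8, C8a; ring A is the carbocycle, ring C the heterocycle, ring B the aryl group on C2). The monocyclic precursors 3–8 carry cyclohexenone locants, whose C1, C2, C3 and C6 become C8a, C8, C7 and C4a.

## Analysis of the target

The target 14 is a flavanone: a chroman-4-one (rings A and C) with a 3,4-dihydroxyphenyl ring B on C2. Ring A is a 1,2,3,4-tetrasubstituted benzene in which C4a carries the C4 ketone, C8a carries O1, C8 carries an (E)-4-hydroxy-3-methylbut-2-enyl chain and C7 a methoxy group; C5 and C6 are unsubstituted. The only stereocentre is C2 (S). It is benzylic, bears O1 and lies β to the C4 carbonyl, so base can open ring C by a retro-oxa-Michael reaction and acid can ionise the C2–O1 bond through the electron-rich ring B; either path racemises it. The second stereochemical element is the E geometry of the trisubstituted side-chain alkene. Sensitive groups are the catechol (oxidation, above all as a phenoxide), the primary allylic alcohol and the C2–O1 bond. The difficulty lies in setting C2 as one enantiomer beside a crowded, contiguously substituted ring A and keeping it to the end. The strategy rests on C8 lying between two oxygen-bearing carbons, C8a (O1) and C7 (OMe). With C5 and C6 at the CH2 level, ring A is a 2-alkylcyclohexane-1,3-dione derivative, and the C4a–C8a bond is then an enol double bond rather than an aromatic bond. Together with the enol of an acetyl group on C4a (C4=C3) it forms a 1,3-dioxygenated diene that can take up an aldehyde across C3 and C8a.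

## Retrosynthetic reasoning

The three hydroxyl groups of 14 are unmasked last. Cutting the three O–Si bonds leads to the tris(silyl) ether 13, in which the catechol is shielded from oxidants and the allylic alcohol from acid. The forward desilylation must not let a phenoxide open ring C.

Ring A of 13 is taken back to the C5,C6-dihydro level, compound 12, by adding two hydrogens across C5–C6. Nothing else changes, but the C4a–C8a bond stops being part of an arene and becomes an ordinary enol ether double bond. The forward reaction is a dehydrogenation driven by aromatisation; it has to spare C2–H and the side chain.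

In 12 ring C is a 2,3-dihydro-4H-pyran-4-one. Its C2–C3 and O1–C8a bonds are cut, the retron of a hetero-Diels–Alder (or aldol–cyclisation) reaction. This gives aldehyde 10, which supplies C2, O1 and ring B, and the bis(silyl) dienol ether 8, which supplies C3, C4, C4a and C8a. Cutting here, and not at O1–C2 or C4–C4a, means the stereocentre arises in a carbonyl addition under catalyst control. Its C–O bond is the former aldehyde C=O bond, so no displacement at an easily ionised benzylic carbon is needed. One ring, two skeletal bonds and the only stereocentre come from one operation. The forward reaction must deliver the exocyclic methylene of 8 to one face of 10 and then close the ring at C8a.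

Diene 8 is the double enol derivative of β-diketone 6, so the two O–Si bonds are cut. The forward step must enolise the acetyl group towards its methyl carbon, the future C3.

The acetyl group of 6 is removed by cutting the bond between the ring carbon (future C4a) and the acetyl carbonyl carbon (future C4), a Claisen-type disconnection to vinylogous ester 5. Kinetic deprotonation of 5 can only give the enolate at that ring carbon, because the other α-carbon is a substituted sp2 centre.

The silyl ether and the enol methyl ether of 5 are cut in turn, leading through 4 to dione 3. Dione 3 is mirror-symmetric, so either carbonyl may become the C7 methoxy carbon and no regiochemical question arises.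

The side chain of 3 is detached at the bond between the dione C2 (future C8) and the allylic CH2, which gives dione 1 and vinyl epoxide 2. The forward allylic alkylation uses the nucleophilic carbon between the two carbonyls and delivers the chain with its E alkene and free primary hydroxyl in one step.

Aldehyde 10 is the bis(silyl) ether of the commercial catechol aldehyde 9.

## Alternatives that were turned down

Alternative 1: Ring A is built by cutting C4a–C8a and C5–C6, which leads to the chiral terminal ynone A2 and the trioxygenated diene A3. In the forward key step a thermal [4+2] cycloaddition joins the CH2 terminus of A3 to the alkyne CH and its ketene acetal carbon to the acyl-bearing alkyne carbon; the adduct expels its acetal substituents and tautomerises to the ring A phenol A1.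
- For: the arene is formed at the correct oxidation level with the regiochemistry fixed by the polarisation of both partners, and the union is convergent. On these points it is stronger than the chosen route, which needs a separate dehydrogenation.
- Against: the stereocentre must be made beforehand in A2, a β-silyloxy ynone that can eliminate on heating. A3 is a fully substituted ketene acetal that is awkward to prepare. Ring C must still be closed from A1 by cleaving the triethylsilyl ether and displacing the benzylic carbinol with inversion, at a carbon that ionises easily because of ring B.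
- Comparison: the chosen strategy uses the aldehyde C=O bond as the future C2–O1 bond, so that bond is never formed by substitution. It closes ring C and sets C2 together, and it reaches 13 in fewer operations after the fragments are joined.

Alternative 2: Ring C is cut at C4–C4a, which leads to the (S)-3-aryl-3-aryloxypropanoic acid A5. In the forward key step A5 is activated with (CF3CO)2O as a mixed anhydride and acylates C4a intramolecularly to give the flavanone triacetate A4.
- For: the chemistry is classical, ring A is aromatic throughout, and C4a is para to the methoxy group and the only position within reach. It is as strong as the chosen route on regiocontrol and stronger on precedent for the ring closure itself.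
- Against: the strongly acidic acylating medium meets a benzylic aryl ether that can ionise or fragment to a cinnamic acid and a phenol, which would erode C2. It also meets a trisubstituted alkene with an allylic acetate, which can add acid or cyclise onto the arene. A5 needs its own enantioselective C–O bond construction, and removing the acetates from A4 calls for conditions under which a flavanone opens.
- Comparison: the chosen route keeps C2 away from strong acid and base after it is formed, and it ends with a buffered desilylation.

Alternative 3: Ring C is cut at C3=C4, which leads to the aryl ether A7 carrying a vinyl group on C2 and a 1-silyloxyvinyl group on C4a. In the forward key step the second-generation Grubbs catalyst joins the two terminal alkenes, with loss of the two CH2 termini as a volatile olefin, to give the 4-silyloxy-2H-chromene A6; fluoride then unveils the ketone together with the other silyl ethers.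
- For: ring closure is neutral, and the ketone is revealed in the final deprotection, so step economy is good. The stereocentre could come from a branched-selective allylic etherification with [Ir(cod)Cl]2 and a chiral phosphoramidite, a well-established intermolecular method. On precedent for the stereo-defining step it is stronger than the chosen route.
- Against: the side-chain trisubstituted alkene of A7 competes in metathesis. The electron-rich enol ether is a reluctant partner. The benzylic and allylic C2–O bond of A7 is prone to ionisation and to double-bond migration by hydride species formed from the catalyst, which would destroy C2. The etherification would also have to use a phenol flanked by two ortho substituents.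
- Comparison: the chosen route has no olefin chemoselectivity problem, and it builds the crowded ring A pattern from a symmetric dione by simple C-alkylation.

Key step: step 7

Assumption: the (S)-BINOL/Ti(O-i-Pr)4 catalyst is taken to direct the nucleophile to the Si face of the aryl aldehyde (giving 2S), as in the allylation and aldol additions of this catalyst class. Should diene 8 respond in the opposite sense, (R)-BINOL is used and nothing else changes.

## Route

Step 1
Reactants: 1 cyclohexane-1,3-dione; 2 2-methyl-2-vinyloxirane
Product: 3 2-[(E)-4-hydroxy-3-methylbut-2-enyl]cyclohexane-1,3-dione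
Conditions: Pd(PPh3)4 (3 mol %), THF, 0 °C → rt; 1 in excess (2 equiv)
Reagents that add atoms: none
Why: Tsuji–Trost allylic alkylation with a vinyl epoxide: zerovalent palladium opens 2 to a zwitterionic π-allyl complex whose alkoxide deprotonates the acidic dione, and the soft enolate attacks the unsubstituted allyl terminus (1,4-addition), C-alkylation being the thermodynamic outcome for 1,3-diones. The E alkene should arise from the π-allyl isomer with the CH2O group syn, and the excess of 1 suppresses double alkylation.

Step 2
Reactants: 3 2-[(E)-4-hydroxy-3-methylbut-2-enyl]cyclohexane-1,3-dione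
Product: 4 2-[(E)-4-hydroxy-3-methylbut-2-enyl]-3-methoxycyclohex-2-en-1-one
Conditions: Me2SO4, K2CO3, acetone, reflux
Reagents that add atoms: dimethyl sulfate, COS(=O)(=O)OC
Why: O-alkylation of the enolised 2-alkyl-1,3-dione with a hard methylating agent (vinylogous ester formation); 3 is symmetric, so only one enol ether can form, and the carbonate base does not deprotonate the allylic alcohol.

Step 3
Reactants: 4 2-[(E)-4-hydroxy-3-methylbut-2-enyl]-3-methoxycyclohex-2-en-1-one
Product: 5 2-[(E)-4-(tert-butyldimethylsilyloxy)-3-methylbut-2-enyl]-3-methoxycyclohex-2-en-1-one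
Conditions: t-BuMe2SiCl, imidazole, DMF, rt
Reagents that add atoms: tert-butyldimethylsilyl chloride, CC(C)(C)[Si](C)(C)Cl
Why: Standard silyl ether formation at the primary alcohol with imidazole as base and nucleophilic catalyst; the vinylogous ester is inert.

Step 4
Reactants: 5 2-[(E)-4-(tert-butyldimethylsilyloxy)-3-methylbut-2-enyl]-3-methoxycyclohex-2-en-1-one
Product: 6 6-acetyl-2-[(E)-4-(tert-butyldimethylsilyloxy)-3-methylbut-2-enyl]-3-methoxycyclohex-2-en-1-one
Conditions: LiN(i-Pr)2 (2.1 equiv), THF, −78 °C; 1-acetyl-1H-benzotriazole, −78 → −20 °C; aq. NH4Cl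
Reagents that add atoms: 1-acetyl-1H-benzotriazole, CC(=O)n1nnc2ccccc21
Why: Kinetic α'-deprotonation of a 3-alkoxycyclohex-2-enone followed by Claisen-type C-acylation with an N-acylbenzotriazole, an acyl donor that favours C- over O-acylation. The second equivalent of base is taken up by the more acidic β-diketone, which protects it from further reaction.

Step 5
Reactants: 6 6-acetyl-2-[(E)-4-(tert-butyldimethylsilyloxy)-3-methylbut-2-enyl]-3-methoxycyclohex-2-en-1-one
Product: 8 1-methoxy-2-[(E)-4-(tert-butyldimethylsilyloxy)-3-methylbut-2-enyl]-3-(trimethylsilyloxy)-4-[1-(trimethylsilyloxy)vinyl]cyclohexa-1,3-diene, via mono(trimethylsilyl) enol ether 7 (not isolated)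
Conditions: Me3SiCl, Et3N, Et2O, rt; filter, concentrate; then LiN(i-Pr)2, THF, −78 °C; Me3SiCl, −78 → 0 °C; salts removed under argon, used crude
Reagents that add atoms: chlorotrimethylsilane, C[Si](C)(C)Cl
Why: Two-stage enol silylation as practised for bis(silyl) dienol ethers of β-dicarbonyl compounds: amine-mediated O-silylation of the enolised diketone gives 7, whose acetyl methyl group is then deprotonated kinetically and trapped on oxygen. Either O-silyl regioisomer of 7 leads to the same diene once the methyl group is deprotonated.

Step 6
Reactants: 9 3,4-dihydroxybenzaldehyde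
Product: 10 3,4-bis(tert-butyldimethylsilyloxy)benzaldehyde
Conditions: t-BuMe2SiCl (2.4 equiv), imidazole, DMF, rt
Reagents that add atoms: tert-butyldimethylsilyl chloride, CC(C)(C)[Si](C)(C)Cl
Why: Standard phenol silylation; the aryl silyl ethers should withstand the Lewis acid, the brief acid treatment and the quinone oxidation, and they fall to fluoride at the end.

Step 7
Reactants: 8 1-methoxy-2-[(E)-4-(tert-butyldimethylsilyloxy)-3-methylbut-2-enyl]-3-(trimethylsilyloxy)-4-[1-(trimethylsilyloxy)vinyl]cyclohexa-1,3-diene; 10 3,4-bis(tert-butyldimethylsilyloxy)benzaldehyde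
Product: 12 (S)-2-[3,4-bis(tert-butyldimethylsilyloxy)phenyl]-8-[(E)-4-(tert-butyldimethylsilyloxy)-3-methylbut-2-enyl]-7-methoxy-2,3,5,6-tetrahydro-4H-chromen-4-one, via silylated aldol adduct 11 (not isolated)
Conditions: (S)-BINOL (20 mol %), Ti(O-i-Pr)4 (10 mol %), 4 Å molecular sieves, Et2O, −20 °C; then CF3CO2H, CH2Cl2, 0 °C, short; aq. NaHCO3
Reagents that add atoms: none
Why: Ti(O-i-Pr)4 and (S)-BINOL form a chiral tetravalent titanium Lewis acid that binds aldehyde 10; the exocyclic methylene of 8 attacks the carbonyl carbon (C2–C3) in a vinylogous Mukaiyama aldol reaction, and silyl transfer to the aldolate gives 11 and frees the catalyst. The closest known reaction type is the BINOL–titanium-catalysed addition of 1,3-bis(silyloxy)dienes of β-dicarbonyl compounds and of 1-alkoxy-3-silyloxydienes to aryl aldehydes followed by acid cyclisation to 2,3-dihydro-4H-pyran-4-ones, a formal hetero-Diels–Alder reaction. With CF3CO2H the trimethylsilyl groups are lost, the freed C2 hydroxyl adds to the C8a carbonyl of the unmasked 1,3-diketone (6-exo-trig, equivalent to addition–elimination at the β-carbon of the enolised diketone), and loss of water leaves C8a=C4a conjugated with the C4 ketone. Ring C is therefore closed through O1–C8a with the former aldehyde oxygen, so the C2–O bond made in the aldol step is never broken and the configuration is carried over. C2 is set by the catalyst alone: the (S)-BINOL complex is expected to shield the Re face of the bound aldehyde, and attack on the Si face gives 2S. The step needs site selectivity within the cross-conjugated triene and one ring size only; the first is secured because the methylene is the sole unsubstituted terminus and both silyloxy groups direct electron density to it while C4a and C8 are fully substituted, the second because only the C8a carbonyl is within reach of the hydroxyl for a six-membered ring. The acid treatment is kept short and cold so that carbonyl addition outpaces ionisation at the benzylic carbon, which would racemise C2.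

Step 8
Reactants: 12 (S)-2-[3,4-bis(tert-butyldimethylsilyloxy)phenyl]-8-[(E)-4-(tert-butyldimethylsilyloxy)-3-methylbut-2-enyl]-7-methoxy-2,3,5,6-tetrahydro-4H-chromen-4-one
Product: 13 (S)-2-[3,4-bis(tert-butyldimethylsilyloxy)phenyl]-8-[(E)-4-(tert-butyldimethylsilyloxy)-3-methylbut-2-enyl]-7-methoxychroman-4-one
Conditions: DDQ (1.1 equiv), benzene, rt
Reagents that add atoms: none
Why: Quinone dehydrogenation of a dihydroarene: hydride abstraction from C5 gives a cation stabilised by O1 at C8a and by the C7 methoxy group (the arenium ion of the product protonated at C6), which loses the C6 proton. Aromatisation is the driving force, so the reaction should run under conditions too mild for attack at C2–C3 or at the allylic silyl ether, and C2 is not involved.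

Step 9
Reactants: 13 (S)-2-[3,4-bis(tert-butyldimethylsilyloxy)phenyl]-8-[(E)-4-(tert-butyldimethylsilyloxy)-3-methylbut-2-enyl]-7-methoxychroman-4-one
Product: 14 (S)-2-(3,4-dihydroxyphenyl)-8-[(E)-4-hydroxy-3-methylbut-2-enyl]-7-methoxychroman-4-one
Conditions: Bu4NF, AcOH (1:1, excess), THF, 0 °C → rt, under argon
Reagents that add atoms: none
Why: Fluoride desilylation of the two aryl silyl ethers and the primary alkyl silyl ether. Acetic acid protonates the phenoxides as they form, which should suppress opening of ring C through the 4'-phenoxide (retro-oxa-Michael) and so racemisation at C2, and it limits oxidation of the catechol.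

## Compound list

1 | cyclohexane-1,3-dione | O=C1CCCC(=O)C1 | starting material
2 | 2-methyl-2-vinyloxirane (isoprene monoepoxide, racemic) | CC1(C=C)CO1 | starting material
3 | 2-[(E)-4-hydroxy-3-methylbut-2-enyl]cyclohexane-1,3-dione | O=C1CCCC(=O)C1C/C=C(\C)CO | intermediate
4 | 2-[(E)-4-hydroxy-3-methylbut-2-enyl]-3-methoxycyclohex-2-en-1-one | COC1=C(C/C=C(\C)CO)C(=O)CCC1 | intermediate
5 | 2-[(E)-4-(tert-butyldimethylsilyloxy)-3-methylbut-2-enyl]-3-methoxycyclohex-2-en-1-one | COC1=C(C/C=C(\C)CO[Si](C)(C)C(C)(C)C)C(=O)CCC1 | intermediate
6 | 6-acetyl-2-[(E)-4-(tert-butyldimethylsilyloxy)-3-methylbut-2-enyl]-3-methoxycyclohex-2-en-1-one (drawn as the diketone; enolised in solution, C6 configuration of no consequence) | COC1=C(C/C=C(\C)CO[Si](C)(C)C(C)(C)C)C(=O)C(C(C)=O)CC1 | intermediate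
7 | 1-{3-[(E)-4-(tert-butyldimethylsilyloxy)-3-methylbut-2-enyl]-4-methoxy-2-(trimethylsilyloxy)cyclohexa-1,3-dien-1-yl}ethanone (mono(trimethylsilyl) enol ether of 6, formed in the flask in step 5) | COC1=C(C/C=C(\C)CO[Si](C)(C)C(C)(C)C)C(O[Si](C)(C)C)=C(CC1)C(C)=O | intermediate
8 | 1-methoxy-2-[(E)-4-(tert-butyldimethylsilyloxy)-3-methylbut-2-enyl]-3-(trimethylsilyloxy)-4-[1-(trimethylsilyloxy)vinyl]cyclohexa-1,3-diene | COC1=C(C/C=C(\C)CO[Si](C)(C)C(C)(C)C)C(O[Si](C)(C)C)=C(CC1)C(=C)O[Si](C)(C)C | intermediate
9 | 3,4-dihydroxybenzaldehyde | O=Cc1ccc(O)c(O)c1 | starting material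
10 | 3,4-bis(tert-butyldimethylsilyloxy)benzaldehyde | O=Cc1ccc(O[Si](C)(C)C(C)(C)C)c(O[Si](C)(C)C(C)(C)C)c1 | intermediate
11 | (S)-3-[3,4-bis(tert-butyldimethylsilyloxy)phenyl]-1-{3-[(E)-4-(tert-butyldimethylsilyloxy)-3-methylbut-2-enyl]-4-methoxy-2-(trimethylsilyloxy)cyclohexa-1,3-dien-1-yl}-3-(trimethylsilyloxy)propan-1-one (silylated aldol adduct, formed in the flask in step 7) | COC1=C(C/C=C(\C)CO[Si](C)(C)C(C)(C)C)C(O[Si](C)(C)C)=C(CC1)C(=O)C[C@@H](c1ccc(O[Si](C)(C)C(C)(C)C)c(O[Si](C)(C)C(C)(C)C)c1)O[Si](C)(C)C | intermediate
12 | (S)-2-[3,4-bis(tert-butyldimethylsilyloxy)phenyl]-8-[(E)-4-(tert-butyldimethylsilyloxy)-3-methylbut-2-enyl]-7-methoxy-2,3,5,6-tetrahydro-4H-chromen-4-one | COC1=C(C/C=C(\C)CO[Si](C)(C)C(C)(C)C)C2=C(CC1)C(=O)C[C@@H](c1ccc(O[Si](C)(C)C(C)(C)C)c(O[Si](C)(C)C(C)(C)C)c1)O2 | intermediate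
13 | (S)-2-[3,4-bis(tert-butyldimethylsilyloxy)phenyl]-8-[(E)-4-(tert-butyldimethylsilyloxy)-3-methylbut-2-enyl]-7-methoxychroman-4-one | COc1ccc2c(c1C/C=C(\C)CO[Si](C)(C)C(C)(C)C)O[C@H](c1ccc(O[Si](C)(C)C(C)(C)C)c(O[Si](C)(C)C(C)(C)C)c1)CC2=O | intermediate
14 | (S)-2-(3,4-dihydroxyphenyl)-8-[(E)-4-hydroxy-3-methylbut-2-enyl]-7-methoxychroman-4-one (CNP0503781.1) | COc1ccc2c(c1C/C=C(\C)CO)O[C@H](c1ccc(O)c(O)c1)CC2=O | target

## Step count and least certain steps

Total: 9 steps. Longest linear sequence: 8 steps (steps 1–5, 7, 8, 9); step 6 is a one-step branch.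

**Step 7 (key step).**
- What may go wrong: facial discrimination may be poor, because the bulky ring-fused diene and the electron-rich, slowly reacting aldehyde leave room for an uncatalysed or silyl-cation-catalysed background addition. Configuration may be lost during the acid closure through ionisation at the benzylic carbon or dehydration of the aldol. Diene 8 may be hydrolysed before it reacts.
- Fallback: it sets out from 10 and 5 and returns at 12; the stereocentre is set on a simple nucleophile and the C4–C4a bond is made by acylation, so diene 8 is not needed (this also covers a wrong enolisation in step 5). Aldehyde 10 is combined under the same (S)-BINOL/Ti(O-i-Pr)4 catalyst with 1-(ethylsulfanyl)-1-(trimethylsilyloxy)ethene in a Mukaiyama aldol addition to give S-ethyl (S)-3-[3,4-bis(tert-butyldimethylsilyloxy)phenyl]-3-hydroxypropanethioate F1. Et3SiCl and imidazole convert it into S-ethyl (S)-3-[3,4-bis(tert-butyldimethylsilyloxy)phenyl]-3-(triethylsilyloxy)propanethioate F2. The kinetic lithium enolate of 5 (LiN(i-Pr)2, THF, −78 °C, used in twofold amount so that no free amide base meets the thioester) is C-acylated by F2 to 6-[(S)-3-[3,4-bis(tert-butyldimethylsilyloxy)phenyl]-3-(triethylsilyloxy)propanoyl]-2-[(E)-4-(tert-butyldimethylsilyloxy)-3-methylbut-2-enyl]-3-methoxycyclohex-2-en-1-one F3. CF3CO2H then removes the triethylsilyl group and closes ring C to 12.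

**Step 8.**
- What may go wrong: hydride abstraction may compete at other activated C–H bonds of 12 (the doubly allylic side-chain CH2, the benzylic C2–H, the allylic CH2–O), or oxidation may continue at C2–C3.
- Fallback: it sets out from 8 and 10 and returns at 13; ring A is aromatised in the open-chain series by selenoxide elimination, and ring C is closed afterwards with inversion. The aldol addition of step 7 is run with (R)-BINOL/Ti(O-i-Pr)4 and worked up with pyridinium p-toluenesulfonate in MeOH at 0 °C (no cyclodehydration) to give 6-[(R)-3-[3,4-bis(tert-butyldimethylsilyloxy)phenyl]-3-hydroxypropanoyl]-2-[(E)-4-(tert-butyldimethylsilyloxy)-3-methylbut-2-enyl]-3-methoxycyclohex-2-en-1-one F4. PhSeCl and pyridine selenenylate the carbon between the two carbonyls to give 6-[(R)-3-[3,4-bis(tert-butyldimethylsilyloxy)phenyl]-3-hydroxypropanoyl]-2-[(E)-4-(tert-butyldimethylsilyloxy)-3-methylbut-2-enyl]-3-methoxy-6-(phenylselanyl)cyclohex-2-en-1-one F5. H2O2 triggers selenoxide syn-elimination towards C5, and the dienone tautomerises to (R)-3-[3,4-bis(tert-butyldimethylsilyloxy)phenyl]-3-hydroxy-1-{2-hydroxy-4-methoxy-3-[(E)-4-(tert-butyldimethylsilyloxy)-3-methylbut-2-enyl]phenyl}propan-1-one F6. A Mitsunobu etherification (PPh3, diisopropyl azodicarboxylate, THF) closes O1–C2 with inversion to 13.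

**Step 4.**
- What may go wrong: O-acylation, proton exchange between the enolate and the acyl donor or the product, or equilibration to the γ-enolate may lower conversion to the C-acyl compound.
- Fallback: it sets out from 5 and returns at 6. The kinetic enolate of 5 (LiN(i-Pr)2, THF, −78 °C) undergoes aldol addition to acetaldehyde to give 2-[(E)-4-(tert-butyldimethylsilyloxy)-3-methylbut-2-enyl]-6-(1-hydroxyethyl)-3-methoxycyclohex-2-en-1-one F7 as a diastereomer mixture, and Dess–Martin oxidation (NaHCO3, CH2Cl2) gives 6.

**Step 1.**
- What may go wrong: the E geometry may erode by π–σ–π isomerisation at the disubstituted allyl terminus, and 3 may be alkylated a second time.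
- Fallback: it sets out from 1 and returns at 4; the geometry is set by an E-selective allylic oxidation instead. Dione 1 is C-alkylated with 1-bromo-3-methylbut-2-ene (aq. KOH, rt) to 2-(3-methylbut-2-enyl)cyclohexane-1,3-dione F8. Me2SO4 and K2CO3 give 3-methoxy-2-(3-methylbut-2-enyl)cyclohex-2-en-1-one F9. Catalytic SeO2 with t-BuOOH in CH2Cl2 hydroxylates the (E)-methyl group of the prenyl unit to give 4.

## Further compounds

F1 | step 7 | S-ethyl (S)-3-[3,4-bis(tert-butyldimethylsilyloxy)phenyl]-3-hydroxypropanethioate | CCSC(=O)C[C@@H](c1ccc(O[Si](C)(C)C(C)(C)C)c(O[Si](C)(C)C(C)(C)C)c1)O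
F2 | step 7 | S-ethyl (S)-3-[3,4-bis(tert-butyldimethylsilyloxy)phenyl]-3-(triethylsilyloxy)propanethioate | CCSC(=O)C[C@@H](c1ccc(O[Si](C)(C)C(C)(C)C)c(O[Si](C)(C)C(C)(C)C)c1)O[Si](CC)(CC)CC
F3 | step 7 | 6-[(S)-3-[3,4-bis(tert-butyldimethylsilyloxy)phenyl]-3-(triethylsilyloxy)propanoyl]-2-[(E)-4-(tert-butyldimethylsilyloxy)-3-methylbut-2-enyl]-3-methoxycyclohex-2-en-1-one | COC1=C(C/C=C(\C)CO[Si](C)(C)C(C)(C)C)C(=O)C(CC1)C(=O)C[C@@H](c1ccc(O[Si](C)(C)C(C)(C)C)c(O[Si](C)(C)C(C)(C)C)c1)O[Si](CC)(CC)CC
F4 | step 8 | 6-[(R)-3-[3,4-bis(tert-butyldimethylsilyloxy)phenyl]-3-hydroxypropanoyl]-2-[(E)-4-(tert-butyldimethylsilyloxy)-3-methylbut-2-enyl]-3-methoxycyclohex-2-en-1-one | COC1=C(C/C=C(\C)CO[Si](C)(C)C(C)(C)C)C(=O)C(CC1)C(=O)C[C@H](c1ccc(O[Si](C)(C)C(C)(C)C)c(O[Si](C)(C)C(C)(C)C)c1)O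
F5 | step 8 | 6-[(R)-3-[3,4-bis(tert-butyldimethylsilyloxy)phenyl]-3-hydroxypropanoyl]-2-[(E)-4-(tert-butyldimethylsilyloxy)-3-methylbut-2-enyl]-3-methoxy-6-(phenylselanyl)cyclohex-2-en-1-one | COC1=C(C/C=C(\C)CO[Si](C)(C)C(C)(C)C)C(=O)C(CC1)([Se]c1ccccc1)C(=O)C[C@H](c1ccc(O[Si](C)(C)C(C)(C)C)c(O[Si](C)(C)C(C)(C)C)c1)O
F6 | step 8 | (R)-3-[3,4-bis(tert-butyldimethylsilyloxy)phenyl]-3-hydroxy-1-{2-hydroxy-4-methoxy-3-[(E)-4-(tert-butyldimethylsilyloxy)-3-methylbut-2-enyl]phenyl}propan-1-one | COc1ccc(C(=O)C[C@H](c2ccc(O[Si](C)(C)C(C)(C)C)c(O[Si](C)(C)C(C)(C)C)c2)O)c(O)c1C/C=C(\C)CO[Si](C)(C)C(C)(C)C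
F7 | step 4 | 2-[(E)-4-(tert-butyldimethylsilyloxy)-3-methylbut-2-enyl]-6-(1-hydroxyethyl)-3-methoxycyclohex-2-en-1-one (diastereomer mixture) | COC1=C(C/C=C(\C)CO[Si](C)(C)C(C)(C)C)C(=O)C(C(C)O)CC1
F8 | step 1 | 2-(3-methylbut-2-enyl)cyclohexane-1,3-dione | CC(C)=CCC1C(=O)CCCC1=O
F9 | step 1 | 3-methoxy-2-(3-methylbut-2-enyl)cyclohex-2-en-1-one | COC1=C(CC=C(C)C)C(=O)CCC1
A1 | alternative 1 | (R)-3-[3,4-bis(tert-butyldimethylsilyloxy)phenyl]-1-{2-hydroxy-4-methoxy-3-[(E)-4-(tert-butyldimethylsilyloxy)-3-methylbut-2-enyl]phenyl}-3-(triethylsilyloxy)propan-1-one | COc1ccc(C(=O)C[C@@H](O[Si](CC)(CC)CC)c2ccc(O[Si](C)(C)C(C)(C)C)c(O[Si](C)(C)C(C)(C)C)c2)c(O)c1C/C=C(\C)CO[Si](C)(C)C(C)(C)C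
A2 | alternative 1 | (R)-5-[3,4-bis(tert-butyldimethylsilyloxy)phenyl]-5-(triethylsilyloxy)pent-1-yn-3-one | C#CC(=O)C[C@@H](O[Si](CC)(CC)CC)c1ccc(O[Si](C)(C)C(C)(C)C)c(O[Si](C)(C)C(C)(C)C)c1
A3 | alternative 1 | 1,3-dimethoxy-2-[(E)-4-(tert-butyldimethylsilyloxy)-3-methylbut-2-enyl]-1-(trimethylsilyloxy)buta-1,3-diene | C=C(OC)C(C/C=C(\C)CO[Si](C)(C)C(C)(C)C)=C(OC)O[Si](C)(C)C
A4 | alternative 2 | (S)-2-(3,4-diacetoxyphenyl)-8-[(E)-4-acetoxy-3-methylbut-2-enyl]-7-methoxychroman-4-one | COc1ccc2c(c1C/C=C(\C)COC(C)=O)O[C@H](c1ccc(OC(C)=O)c(OC(C)=O)c1)CC2=O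
A5 | alternative 2 | (S)-3-(3,4-diacetoxyphenyl)-3-{2-[(E)-4-acetoxy-3-methylbut-2-enyl]-3-methoxyphenoxy}propanoic acid | COc1cccc(O[C@H](c2ccc(OC(C)=O)c(OC(C)=O)c2)CC(=O)O)c1C/C=C(\C)COC(C)=O
A6 | alternative 3 | (S)-2-[3,4-bis(tert-butyldimethylsilyloxy)phenyl]-4-(tert-butyldimethylsilyloxy)-8-[(E)-4-(tert-butyldimethylsilyloxy)-3-methylbut-2-enyl]-7-methoxy-2H-chromene | COc1ccc2c(c1C/C=C(\C)CO[Si](C)(C)C(C)(C)C)O[C@H](c1ccc(O[Si](C)(C)C(C)(C)C)c(O[Si](C)(C)C(C)(C)C)c1)C=C2O[Si](C)(C)C(C)(C)C
A7 | alternative 3 | 1-{(S)-1-[3,4-bis(tert-butyldimethylsilyloxy)phenyl]allyloxy}-2-[(E)-4-(tert-butyldimethylsilyloxy)-3-methylbut-2-enyl]-3-methoxy-6-[1-(tert-butyldimethylsilyloxy)vinyl]benzene | COc1ccc(C(=C)O[Si](C)(C)C(C)(C)C)c(O[C@@H](C=C)c2ccc(O[Si](C)(C)C(C)(C)C)c(O[Si](C)(C)C(C)(C)C)c2)c1C/C=C(\C)CO[Si](C)(C)C(C)(C)C
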